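## Structural features

The target is a pentabrominated 2,2'-dihydroxydiphenyl ether. Two benzene rings are joined only by one ether oxygen, which links C6 of ring A to C1' of ring B. Ring A carries OH at C1 and bromine at C2 and C4, ortho and para to its hydroxyl. Ring B carries OH at C6' and bromine at C2', C4' and C5', and C3' is its only unsubstituted carbon. There is no stereocentre, so nothing has to be set or preserved in that respect. The fragile parts are the five aryl C–Br bonds, which exclude metal–halogen exchange and reductive steps late in the route, and the two phenols, which are easily over-brominated or oxidised. The real difficulty is regiochemical and lies in ring B: C5'–Br is ortho to the C6' hydroxyl, yet C3', para to that hydroxyl, must stay C–H, so brominating ring B after its hydroxyl is free would have to favour ortho over para and cannot be trusted. The key step uses the fact that both hydroxyl-bearing carbons, C1 and C6', are ortho to the ether-bearing carbons C6 and C1'. Each hydroxyl can therefore be carried as a formyl group: on ring A it activates C6 for ether formation, on ring B it keeps the two oxygens of a formal catechol distinct, and both are converted to OH in one oxidation.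

## Logic of the disconnections

7 to 6: the C2–Br bond of ring A is cut. With C4 already brominated and C6 bearing the ether oxygen, C2 is the only carbon of ring A that the C1 hydroxyl activates, so this bromine can be added last. The gain is that ring A enters the route with a single bromine, which keeps its formyl-bearing ring less electron-poor and less crowded for the oxidation. The demand is that one equivalent of Br2 takes C2 of ring A and leaves C3' of ring B alone. C3' is para to the C6' hydroxyl, but it sits between two bromines on a ring that already carries three.

6 to 4 (through 5): the C1–O and C6'–O bonds of the two hydroxyls are cut and each carbon is traced back to a C–CHO bond. Both carbons are ortho to the ether linkage, so a formyl group can stand for each hydroxyl. This avoids any differentiation of catechol oxygens and supplies the activating group for the ether synthesis on ring A. The demand is that aryl migration beats hydride migration at both formyl groups, on rings that carry bromine.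

4 to 2 and 3: the C6–O ether bond is cut. C6 is ortho to the formyl-bearing C1, the position where an addition–elimination substitution is activated, and 3 carries fluoride there. Two monocyclic aldehydes of similar size result, and the route becomes convergent. The demand is that the weak, doubly flanked phenoxide of 2 displaces fluoride in preference to the bromides that are also ortho or para to a formyl group.

2 to 1: the two C–Br bonds ortho and para to the phenolic oxygen are cut (C2' and C4' in the numbering of the target). These are the bromines that only the C1' oxygen can direct. The third bromine, at C5', is meta to that oxygen and could later be directed only by the C6' hydroxyl, in competition with C3'. It is therefore taken from the starting material 1. The gain is that all three bromines of ring B are fixed before the rings are joined. The demand is a clean double bromination that stops at two and does not displace the formyl group.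

## Other disconnections considered

Alternative 1: The cut removes the C1'–O ether bond and the C2'–Br bond of ring B together. The C6' hydroxyl is carried as a pinacol boronate and the ring A hydroxyl as a methyl ether.
- Forward key step: iPrMgCl·LiCl would exchange the iodine of the iodo triflate A2 for magnesium, and loss of triflate would give a 3-boryl-5-bromoaryne. The magnesium phenoxide of 3,5-dibromo-2-methoxyphenol A3 would add at the aryne carbon next to boron. The aryl–magnesium species left at C2' would be brominated with C2Br2Cl4 to give the boronate A1.
- In its favour: an aryne is so electrophilic that the poor nucleophilicity of a hindered bromophenoxide matters much less than in an addition–elimination substitution; on this point the alternative is the better. Oxidation of a C–B bond to C–OH is also more dependable than aryl migration in an electron-poor aldehyde, again a point for the alternative. The C2' bromine is placed by construction, which equals the chosen plan.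
- Against it: A2 needs a separate synthesis of several steps. The iodine–magnesium exchange must be selective in the presence of four aryl bromides. The regiochemistry of the addition rests on the directing effect of boron, with the C4' bromine as a second influence.
- Structural comparison: A1 still lacks the C5' bromine. After oxidation of boron, ring B would have to be brominated ortho to the new hydroxyl in competition with the para carbon C3', the problem the chosen plan removes through its starting material. A methyl ether must also be cleaved at the end.
- Step economy: the preparation of A2, the key step, oxidation, bromination and demethylation make this route clearly longer than four steps.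

Alternative 2: The cut opens ring A at C2–C3 and C5–C6, so that ring A is built from acyclic pieces.
- Forward key step: the aryloxyacetone A5, obtained by O-alkylation of 2,4-dibromo-6-methoxyphenol A7, would condense under aqueous NaOH through both α-carbons with the two formyl groups of bromomalonaldehyde A6. Two dehydrations would give the phenol A4.
- In its favour: the ether is made by substitution at an sp3 carbon, which is easy even for a weak phenoxide; here the alternative is better than the chosen ether synthesis. The pattern of ring A (OH at C1, ether at C6, bromine at C4) follows from the construction without any regiochemical question, which equals the chosen plan.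
- Against it: condensations of this kind are dependable mainly with ketones activated at both α-carbons, and the methyl side of A5 is not activated. A6 is a base-sensitive, enolised dialdehyde whose anion is a poor electrophile and which can lose bromide. The mechanism needs two aldol condensations in sequence, against a single well-understood migration in the chosen key step.
- Structural comparison: A4 still needs bromine at C2 and at C5' and cleavage of the methyl ether, and the C5' against C3' competition returns once the ring B hydroxyl is free.
- Step economy: about five steps from A7, comparable in number but with the uncertain chemistry at the centre and at the end.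

Alternative 3: The cut removes the aromaticity of ring A together with its two C–Br bonds; ring A is carried as a cyclohexanone.
- Forward key step: the racemic aryloxy ketone A9, from A7 by O-alkylation with an α-halocyclohexanone, would be treated with about four equivalents of Br2 in acetic acid. α-Bromination and loss of HBr would aromatise the ring, and the new phenol would be brominated at C2 and C4 in the same pot to give A8.
- In its favour: the ether is again formed at an sp3 carbon, a point on which the alternative is better. One operation delivers the phenol and both bromines of ring A. On paper the route (alkylation, aromatising bromination, C5' bromination, demethylation) is as short as the chosen one, so step economy is equal.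
- Against it: bromination at the α-carbon that bears the aryloxy group would give an α-bromo ether from which the phenoxide of A7 can be expelled, so the ether linkage is at risk. The bromine stoichiometry must fall between incomplete aromatisation and over-bromination. Ring B, activated by its methoxy group, could be brominated at C3' or C5' during the same operation.
- Structural and mechanistic comparison: the C5' bromine and the demethylation remain for the end, with the same ortho against para problem. The key step is a cascade of several bromination and elimination events, where the chosen plan relies on one defined rearrangement.

Key step: step 3

Assumption: 2-bromo-6-hydroxybenzaldehyde (1) and 4-bromo-2-fluorobenzaldehyde (3) are taken as purchasable; the labels C1–C6 (ring A) and C1'–C6' (ring B) are those of the target throughout.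

Remark on the chemistry: the key-step precursor 4 and product 6 carry four bromines, with ring B complete, so that no bromination of ring B is needed after its hydroxyl is set free.

## Route

Step 1
Reactants: 1 2-bromo-6-hydroxybenzaldehyde
Product: 2 2,3,5-tribromo-6-hydroxybenzaldehyde
Conditions: Br2 (2.1 equiv), NaOAc, AcOH, rt
Reagents that add atoms: bromine, BrBr
Why: Electrophilic aromatic bromination of a salicylaldehyde; the hydroxyl directs to its free ortho and para carbons, the formyl group (meta) and the resident bromine (ortho/para) point to the same two carbons, and the remaining C–H is meta to the hydroxyl, so a single dibromination product is expected, with acetate taking up the HBr.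

Step 2
Reactants: 2 2,3,5-tribromo-6-hydroxybenzaldehyde; 3 4-bromo-2-fluorobenzaldehyde
Product: 4 2,3,5-tribromo-6-(5-bromo-2-formylphenoxy)benzaldehyde
Conditions: K2CO3, DMAc, 110 °C
Reagents that add atoms: none
Why: Nucleophilic aromatic substitution by addition–elimination; the ortho formyl group of 3 stabilises the Meisenheimer adduct and fluoride is the best leaving group for this mechanism, so the C–F carbon should be attacked in preference to the bromine-bearing carbons, while heat and a dipolar aprotic solvent compensate for the weak, flanked phenoxide of 2.

Step 3
Reactants: 4 2,3,5-tribromo-6-(5-bromo-2-formylphenoxy)benzaldehyde
Product: 6 2,3,5-tribromo-6-(5-bromo-2-hydroxyphenoxy)phenol, via bis-formate 5 (not isolated)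
Conditions: mCPBA (3 equiv), CH2Cl2, 40 °C; aq. Na2SO3 wash; K2CO3, MeOH, rt
Reagents that add atoms: mCPBA (3-chloroperoxybenzoic acid), OOC(=O)c1cccc(Cl)c1
Why: Baeyer–Villiger (Dakin-type) oxidation: the peracid adds to each formyl carbonyl to give a Criegee adduct, the aryl carbon (C1 of ring A, C6' of ring B) migrates from carbon to the nearer peroxide oxygen as 3-chlorobenzoate leaves, and the two aryl formates of 5 are then cleaved by transesterification with methanol, so that each C–CHO becomes C–OH with the oxygen coming from the peracid. The closest known reaction type is the mCPBA oxidation of ortho-alkoxy and ortho-aryloxy benzaldehydes to aryl formates followed by mild basic solvolysis. No ring is closed and no stereocentre is formed. The selectivity needed is aryl over hydride migration at both aldehydes; in each ring the ether oxygen is ortho to the migrating carbon and its lone pair stabilises the electron-deficient migrating terminus, and the acidic, water-free medium withholds the base that would remove the formyl hydrogen of the adduct and lead to the carboxylic acid. Ring A should react first, because its ether carbon has only one ortho neighbour and the oxygen lone pair can align with that ring; ring B is slower, since three bromines withdraw electron density and its flanked ether oxygen is twisted, which is why excess peracid, gentle heating and a long reaction time are planned. Aryl bromides and the diaryl ether are inert to the peracid, and the excess oxidant is destroyed before base is added so that the liberated phenoxides are not oxidised.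

Step 4
Reactants: 6 2,3,5-tribromo-6-(5-bromo-2-hydroxyphenoxy)phenol
Product: 7 2,3,5-tribromo-6-(3,5-dibromo-2-hydroxyphenoxy)phenol
Conditions: Br2 (1.0 equiv), AcOH, rt
Reagents that add atoms: bromine, BrBr
Why: Electrophilic bromination of a phenol; in ring A the C1 hydroxyl activates C2, its only free ortho carbon (C4 is brominated, C6 bears the ether oxygen), whereas the one free carbon of ring B, C3', lies between two bromines on a ring deactivated by three, so one equivalent of Br2 in acetic acid, where both phenols react as neutral species, should go to ring A.

## Compound list

1 | 2-bromo-6-hydroxybenzaldehyde | O=Cc1c(Br)cccc1O | starting material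
2 | 2,3,5-tribromo-6-hydroxybenzaldehyde | O=Cc1c(Br)c(Br)cc(Br)c1O | intermediate
3 | 4-bromo-2-fluorobenzaldehyde | O=Cc1ccc(Br)cc1F | starting material
4 | 2,3,5-tribromo-6-(5-bromo-2-formylphenoxy)benzaldehyde | O=Cc1ccc(Br)cc1Oc1c(Br)cc(Br)c(Br)c1C=O | intermediate
5 | 2,3,5-tribromo-6-[5-bromo-2-(formyloxy)phenoxy]phenyl formate | O=COc1ccc(Br)cc1Oc1c(Br)cc(Br)c(Br)c1OC=O | intermediate (not isolated)
6 | 2,3,5-tribromo-6-(5-bromo-2-hydroxyphenoxy)phenol | Oc1ccc(Br)cc1Oc1c(Br)cc(Br)c(Br)c1O | intermediate
7 | 2,3,5-tribromo-6-(3,5-dibromo-2-hydroxyphenoxy)phenol | Oc1c(Br)cc(Br)cc1Oc1c(Br)cc(Br)c(Br)c1O | target

## Step count and least certain steps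

Total step count: 4. Longest linear sequence: 4 steps (1 to 7); compound 3 is used as purchased.

Step 3 (key step). The most likely failure is hydride migration in the Criegee adduct of the ring B formyl group, or very slow addition of the peracid to that crowded carbonyl. The ring carries three bromines, and its ether oxygen, flanked at C2' and C6', cannot donate well to the migrating carbon, so part of the material could end as a carboxylic acid. The fallback sets out from 4 and comes back at 6. It replaces the formyl groups by acetyl groups, so that the competing migrating group is methyl instead of hydrogen. Addition of MeMgBr in THF at low temperature to both aldehydes should give 1-{4-bromo-2-[3,4,6-tribromo-2-(1-hydroxyethyl)phenoxy]phenyl}ethan-1-ol F1 as a mixture of diastereomers, whose two carbinol centres are removed in the next operation. Oxidation with Dess–Martin periodinane should give 1-[2-(2-acetyl-3,4,6-tribromophenoxy)-4-bromophenyl]ethan-1-one F2. Baeyer–Villiger oxidation of this aryl methyl ketone with trifluoroperacetic acid (from trifluoroacetic anhydride and urea–hydrogen peroxide, buffered with Na2HPO4) should give 2,3,5-tribromo-6-[2-(acetyloxy)-5-bromophenoxy]phenyl acetate F3, and K2CO3 in methanol should then release 6.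

Step 2. The most likely failure is sluggish attack of the weak phenoxide of 2, which is flanked by a bromine and a formyl group. The prolonged heating then needed would let base-induced degradation of the aldehydes and substitution of the activated bromides (ortho or para to a formyl group) compete. The fallback sets out from 2 and comes back at 4, and forms the ether by ligand coupling at iodine instead of addition–elimination. 4-Bromo-2-iodobenzaldehyde (O=Cc1ccc(Br)cc1I) would be oxidised with mCPBA and toluenesulfonic acid in acetonitrile and treated with 1,3,5-trimethoxybenzene to give (5-bromo-2-formylphenyl)(2,4,6-trimethoxyphenyl)iodonium 4-methylbenzenesulfonate F4. Reaction of F4 with 2 and K2CO3 in acetonitrile at or slightly above room temperature should transfer the electron-poor formyl-bearing aryl group to the phenoxide oxygen, a known metal-free O-arylation that tolerates hindered and acidic phenols, and give 4.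

Step 4. The most likely failure is incomplete discrimination between the rings, so that bromination at C3' of ring B (para to the C6' hydroxyl) begins before ring A is fully converted; this could happen if traces of base let the more acidic ring B phenol react as its phenoxide. The fallback sets out from 2 and comes back at 7; it removes the late bromination by bringing the C2 bromine in with the electrophile. Substitution of 2,4-dibromo-6-fluorobenzaldehyde (O=Cc1c(F)cc(Br)cc1Br) by the phenoxide of 2 under the conditions of step 2 should give 2,3,5-tribromo-6-(3,5-dibromo-2-formylphenoxy)benzaldehyde F5. The twofold peracid oxidation of step 3 would then proceed through 2,3,5-tribromo-6-[3,5-dibromo-2-(formyloxy)phenoxy]phenyl formate F6 (not isolated) and give 7 directly after methanolysis. The price is a ring A aldehyde that is flanked on both sides and more electron-poor in the oxidation.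

## Further compounds

F1 | step 3 | 1-{4-bromo-2-[3,4,6-tribromo-2-(1-hydroxyethyl)phenoxy]phenyl}ethan-1-ol (mixture of diastereomers) | CC(O)c1ccc(Br)cc1Oc1c(Br)cc(Br)c(Br)c1C(C)O
F2 | step 3 | 1-[2-(2-acetyl-3,4,6-tribromophenoxy)-4-bromophenyl]ethan-1-one | CC(=O)c1ccc(Br)cc1Oc1c(Br)cc(Br)c(Br)c1C(C)=O
F3 | step 3 | 2,3,5-tribromo-6-[2-(acetyloxy)-5-bromophenoxy]phenyl acetate | CC(=O)Oc1ccc(Br)cc1Oc1c(Br)cc(Br)c(Br)c1OC(C)=O
F4 | step 2 | (5-bromo-2-formylphenyl)(2,4,6-trimethoxyphenyl)iodonium 4-methylbenzenesulfonate | O=Cc1ccc(Br)cc1[I+]c1c(OC)cc(OC)cc1OC.Cc1ccc(cc1)S(=O)(=O)[O-]
F5 | step 4 | 2,3,5-tribromo-6-(3,5-dibromo-2-formylphenoxy)benzaldehyde | O=Cc1c(Br)cc(Br)cc1Oc1c(Br)cc(Br)c(Br)c1C=O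
F6 | step 4 | 2,3,5-tribromo-6-[3,5-dibromo-2-(formyloxy)phenoxy]phenyl formate | O=COc1c(Br)cc(Br)cc1Oc1c(Br)cc(Br)c(Br)c1OC=O
A1 | alternative 1 | 2-[3,5-dibromo-2-(3,5-dibromo-2-methoxyphenoxy)phenyl]-4,4,5,5-tetramethyl-1,3,2-dioxaborolane | COc1c(Br)cc(Br)cc1Oc1c(Br)cc(Br)cc1B1OC(C)(C)C(C)(C)O1
A2 | alternative 1 | 4-bromo-2-iodo-6-(4,4,5,5-tetramethyl-1,3,2-dioxaborolan-2-yl)phenyl trifluoromethanesulfonate | CC1(C)OB(OC1(C)C)c1cc(Br)cc(I)c1OS(=O)(=O)C(F)(F)F
A3 | alternative 1 | 3,5-dibromo-2-methoxyphenol | COc1c(Br)cc(Br)cc1O
A4 | alternative 2 | 4-bromo-2-(2,4-dibromo-6-methoxyphenoxy)phenol | COc1cc(Br)cc(Br)c1Oc1cc(Br)ccc1O
A5 | alternative 2 | 1-(2,4-dibromo-6-methoxyphenoxy)propan-2-one | CC(=O)COc1c(Br)cc(Br)cc1OC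
A6 | alternative 2 | 2-bromopropanedial (bromomalonaldehyde) | O=CC(Br)C=O
A7 | alternative 2 | 2,4-dibromo-6-methoxyphenol | COc1cc(Br)cc(Br)c1O
A8 | alternative 3 | 2,4-dibromo-6-(2,4-dibromo-6-methoxyphenoxy)phenol | COc1cc(Br)cc(Br)c1Oc1cc(Br)cc(Br)c1O
A9 | alternative 3 | 2-(2,4-dibromo-6-methoxyphenoxy)cyclohexan-1-one (racemic) | COc1cc(Br)cc(Br)c1OC1CCCCC1=O
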